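**Assumption:** the target has no stereocentre and no stereogenic double bond, so it is achiral and needs no enantiocontrol; the linker is read as (CH2)14 (C30H42O8).

## Retrosynthetic overview

1. Both ring–CH2 bonds are cut: the target comes from two molecules of 2-hydroxy-5-methoxy-6-methyl-1,4-benzoquinone and tetradecanedial, joined by a double intermolecular aldol-type (Knoevenagel) condensation at the quinone C3–H with in situ Hantzsch-ester reduction.
2. The hydroxyquinone comes from mirror-symmetric 4,6-dimethoxy-5-methylbenzene-1,3-diol by oxidative mono-demethylation; the symmetry fixes the regiochemistry (OMe next to Me, OH para to OMe).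
3. That diol comes from 2,6-dimethoxytoluene by dibromination, double borylation and boronate oxidation.
4. Tetradecanedial comes from tetradecanedioic acid by reduction and re-oxidation.
5. Ring order: no ring is built; both six-membered carbocycles come from the arene starting material and are raised to the quinone level before the coupling, so the last step needs no protecting groups.

## Route

Step 1
Reactants: 1 2,6-dimethoxytoluene
Product: 2 1,5-dibromo-2,4-dimethoxy-3-methylbenzene
Conditions: NBS (2.2 equiv), MeCN, 0 °C → 40 °C, dark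
Reagents that add atoms: N-bromosuccinimide, O=C1CCC(=O)N1Br
Why: Electrophilic aromatic bromination goes twice at the two ring positions that are ortho to one methoxy group and para to the other, leaving the position meta to both ethers and the methyl group untouched.

Step 2
Reactants: 2 1,5-dibromo-2,4-dimethoxy-3-methylbenzene
Product: 3 2,2'-(4,6-dimethoxy-5-methyl-1,3-phenylene)bis(4,4,5,5-tetramethyl-1,3,2-dioxaborolane)
Conditions: B2pin2 (2.6 equiv), PdCl2(dppf) (5 mol%; dppf = 1,1'-bis(diphenylphosphino)ferrocene), KOAc (6 equiv), 1,4-dioxane, 90 °C, N2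
Reagents that add atoms: bis(pinacolato)diboron, CC1(C)OB(OC1(C)C)B1OC(C)(C)C(C)(C)O1
Why: In this double Miyaura borylation, zerovalent palladium inserts into each aryl C–Br bond and acetate-assisted transmetalation with B2pin2 gives the aryl boronate without touching the ethers.

Step 3
Reactants: 3 2,2'-(4,6-dimethoxy-5-methyl-1,3-phenylene)bis(4,4,5,5-tetramethyl-1,3,2-dioxaborolane)
Product: 4 4,6-dimethoxy-5-methylbenzene-1,3-diol
Conditions: 30% aq H2O2 (2.5 equiv), NaHCO3, THF/H2O, 0 °C → rt, N2; Na2S2O3 quench
Reagents that add atoms: hydrogen peroxide, OO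
Why: In this boronate oxidation, hydroperoxide adds to boron and the aryl group migrates from boron to oxygen at the same carbon, turning both C–B bonds into phenols, while the bicarbonate buffer and inert atmosphere protect the electron-rich diol from autoxidation.

Step 4
Reactants: 4 4,6-dimethoxy-5-methylbenzene-1,3-diol
Product: 5 2-hydroxy-5-methoxy-6-methylcyclohexa-2,5-diene-1,4-dione
Conditions: PhI(OAc)2 (1.05 equiv), MeCN/H2O 2:1, 0 °C, 30 min (4 added slowly to the oxidant)
Reagents that add atoms: water, O
Why: In this oxidative demethylation of a methoxyphenol by PhI(OAc)2, the phenoxenium ion is hydrated at a methoxy-bearing carbon and loses methanol, and because 4 has a mirror plane every mode of oxidation gives the same product, which rests as the 2-hydroxy-1,4-quinone tautomer.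

Step 5
Reactants: 6 tetradecanedioic acid
Product: 7 tetradecane-1,14-diol
Conditions: LiAlH4 (3 equiv), THF, 0 °C → reflux; aqueous work-up
Reagents that add atoms: none
Why: Hydride reduction of both carboxylic acids to primary alcohols by LiAlH4 is a standard transformation and the saturated chain carries no competing group.

Step 6
Reactants: 7 tetradecane-1,14-diol
Product: 8 tetradecanedial
Conditions: TEMPO (2,2,6,6-tetramethylpiperidin-1-oxyl, 10 mol%), PhI(OAc)2 (2.4 equiv), CH2Cl2, rt; used at once
Reagents that add atoms: none
Why: The oxoammonium (TEMPO/PhI(OAc)2) oxidation of primary alcohols stops at the aldehyde under anhydrous conditions, so no over-oxidation to the acid occurs.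

Step 7
Reactants: 5 2-hydroxy-5-methoxy-6-methylcyclohexa-2,5-diene-1,4-dione (2.2 equiv); 8 tetradecanedial (1.0 equiv)
Product: 12 3,3'-(tetradecane-1,14-diyl)bis(2-hydroxy-5-methoxy-6-methylcyclohexa-2,5-diene-1,4-dione), via quinone methide aldehyde 9 (not isolated), via monoalkylated quinone aldehyde 10 (not isolated), via monoalkylated quinone methide 11 (not isolated)
Conditions: Hantzsch ester (diethyl 2,6-dimethyl-1,4-dihydropyridine-3,5-dicarboxylate, 2.5 equiv), L-proline (20 mol%), CH2Cl2, 25 °C, N2, 24 h; aerobic work-up
Reagents that add atoms: none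
Why: The only ring C–H of 5 is the α-carbon of a vinylogous carboxylic acid, so it adds to the proline-activated aldehyde in an aldol-type Knoevenagel condensation (Mannich-type addition to the iminium, then loss of proline), and the electrophilic quinone methide is reduced at once by hydride transfer from the Hantzsch ester (three-component reductive alkylation), first at one chain end and then at the other, with no stereocentre formed.

## Compound list

1 | 2,6-dimethoxytoluene (1,3-dimethoxy-2-methylbenzene) | COc1cccc(OC)c1C | starting material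
2 | 1,5-dibromo-2,4-dimethoxy-3-methylbenzene | COc1c(Br)cc(Br)c(OC)c1C | intermediate
3 | 2,2'-(4,6-dimethoxy-5-methyl-1,3-phenylene)bis(4,4,5,5-tetramethyl-1,3,2-dioxaborolane) | COc1c(B2OC(C)(C)C(C)(C)O2)cc(B2OC(C)(C)C(C)(C)O2)c(OC)c1C | intermediate
4 | 4,6-dimethoxy-5-methylbenzene-1,3-diol | COc1c(O)cc(O)c(OC)c1C | intermediate
5 | 2-hydroxy-5-methoxy-6-methylcyclohexa-2,5-diene-1,4-dione (2-hydroxy-5-methoxy-6-methyl-1,4-benzoquinone) | COC1=C(C)C(=O)C(O)=CC1=O | intermediate
6 | tetradecanedioic acid | OC(=O)CCCCCCCCCCCCC(O)=O | starting material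
7 | tetradecane-1,14-diol | OCCCCCCCCCCCCCCO | intermediate
8 | tetradecanedial | O=CCCCCCCCCCCCCC=O | intermediate
9 | 14-(3-methoxy-4-methyl-2,5,6-trioxocyclohex-3-en-1-ylidene)tetradecanal (formed in situ in step 7; alkene geometry undefined) | COC1=C(C)C(=O)C(=O)C(=CCCCCCCCCCCCCC=O)C1=O | intermediate
10 | 14-(2-hydroxy-5-methoxy-4-methyl-3,6-dioxocyclohexa-1,4-dien-1-yl)tetradecanal (formed in situ in step 7) | COC1=C(C)C(=O)C(O)=C(CCCCCCCCCCCCCC=O)C1=O | intermediate
11 | 2-hydroxy-5-methoxy-3-[14-(3-methoxy-4-methyl-2,5,6-trioxocyclohex-3-en-1-ylidene)tetradecyl]-6-methylcyclohexa-2,5-diene-1,4-dione (formed in situ in step 7; alkene geometry undefined) | COC1=C(C)C(=O)C(O)=C(CCCCCCCCCCCCCC=C2C(=O)C(=O)C(C)=C(OC)C2=O)C1=O | intermediate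
12 | 3,3'-(tetradecane-1,14-diyl)bis(2-hydroxy-5-methoxy-6-methylcyclohexa-2,5-diene-1,4-dione), CNP0278640.0, achiral | COC1=C(C)C(=O)C(O)=C(CCCCCCCCCCCCCCC2=C(O)C(=O)C(C)=C(OC)C2=O)C1=O | target

## Step count and risks

Total step count: 7. Longest linear sequence: 5 steps (steps 1, 2, 3, 4, 7); the chain branch is 3 steps (5, 6, 7).

The three steps most likely to fail:

1. Step 7, the double reductive Knoevenagel coupling. Risks are Michael addition of a second molecule of 5 to the quinone methide (2:1 adducts), displacement of the quinone methoxy group by proline, and incomplete reaction at the second chain end. The fallback sets out from 4 (with 7 as the chain source) and comes back at 12, and no longer uses the quinone as the nucleophile. 4 is protected with MOMCl/iPr2NEt in CH2Cl2 as 2,4-dimethoxy-1,5-bis(methoxymethoxy)-3-methylbenzene F1, and 7 is converted with CBr4/PPh3 in CH2Cl2 into 1,14-dibromotetradecane F2. F1 is lithiated at its only ring C–H, which lies between the two MOM ethers (n-BuLi, THF, 0 °C, directed ortho-metalation), and the aryllithium is alkylated with 0.45 equiv of F2 in THF/DMPU to give 1,14-bis[3,5-dimethoxy-2,6-bis(methoxymethoxy)-4-methylphenyl]tetradecane F3. HCl in MeOH removes the four MOM groups to give 2,2'-(tetradecane-1,14-diyl)bis(4,6-dimethoxy-5-methylbenzene-1,3-diol) F4. PhI(OAc)2 (2.1 equiv) in MeCN/H2O then demethylates each mirror-symmetric ring oxidatively, as in step 4, to give 12.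

2. Step 2, the double borylation. Risks are an incomplete second borylation and protodeboronation next to the methoxy groups. The fallback sets out from 1 and comes back at 4, introducing the two oxygens through carbonyl chemistry instead of boron. Rieche diformylation of 1 (Cl2CHOMe and TiCl4 in excess, CH2Cl2, 0 °C → rt) gives 4,6-dimethoxy-5-methylbenzene-1,3-dicarbaldehyde F5. Baeyer–Villiger oxidation with mCPBA in CH2Cl2, in which the electron-rich aryl group migrates, gives 4,6-dimethoxy-5-methyl-1,3-phenylene diformate F6. Methanolysis with K2CO3 in MeOH under N2 gives 4.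

3. Step 4, the oxidative demethylation to the hydroxyquinone. Risks are oxidative coupling through the free ring position of 4, over-oxidation, and loss of the polar, acidic product to the aqueous phase. The fallback sets out from 1 and comes back at 5, building the hydroxyquinone by acetoxylation of a simpler quinone. Mono-demethylation of 1 with EtSNa in DMF at 140 °C gives 3-methoxy-2-methylphenol F7. Oxidation with potassium nitrosodisulfonate ON(SO3K)2 in aqueous KH2PO4/acetone gives 2-methoxy-3-methyl-1,4-benzoquinone F8. Thiele–Winter acetoxylation (Ac2O, catalytic H2SO4, rt) is expected to enter mainly para to the methoxy group and give 5-methoxy-6-methylbenzene-1,2,4-triyl triacetate F9. HCl in MeOH under N2 gives 5-methoxy-6-methylbenzene-1,2,4-triol F10, which air (or FeCl3) oxidises to 5.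

## Further compounds

F1 | step 7 | 2,4-dimethoxy-1,5-bis(methoxymethoxy)-3-methylbenzene | COCOc1cc(OCOC)c(OC)c(C)c1OC
F2 | step 7 | 1,14-dibromotetradecane | BrCCCCCCCCCCCCCCBr
F3 | step 7 | 1,14-bis[3,5-dimethoxy-2,6-bis(methoxymethoxy)-4-methylphenyl]tetradecane | COCOc1c(OC)c(C)c(OC)c(OCOC)c1CCCCCCCCCCCCCCc1c(OCOC)c(OC)c(C)c(OC)c1OCOC
F4 | step 7 | 2,2'-(tetradecane-1,14-diyl)bis(4,6-dimethoxy-5-methylbenzene-1,3-diol) | COc1c(C)c(OC)c(O)c(CCCCCCCCCCCCCCc2c(O)c(OC)c(C)c(OC)c2O)c1O
F5 | step 2 | 4,6-dimethoxy-5-methylbenzene-1,3-dicarbaldehyde | COc1c(C=O)cc(C=O)c(OC)c1C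
F6 | step 2 | 4,6-dimethoxy-5-methyl-1,3-phenylene diformate | COc1c(OC=O)cc(OC=O)c(OC)c1C
F7 | step 4 | 3-methoxy-2-methylphenol | COc1cccc(O)c1C
F8 | step 4 | 2-methoxy-3-methyl-1,4-benzoquinone | COC1=C(C)C(=O)C=CC1=O
F9 | step 4 | 5-methoxy-6-methylbenzene-1,2,4-triyl triacetate | COc1c(C)c(OC(C)=O)c(OC(C)=O)cc1OC(C)=O
F10 | step 4 | 5-methoxy-6-methylbenzene-1,2,4-triol | COc1c(C)c(O)c(O)cc1O
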